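## Retrosynthetic overview

Disconnections are listed from the first bond made to the last; read upward for the retrosynthesis.

- Ring A is bought aromatic: phloroacetophenone 1 → (two C–CH3 bonds) → 2 → (two O–CH3 bonds) → 3.
- Cα=Cβ bond: 3 + 2-methoxybenzaldehyde 4 (ring B, bought aromatic) → chalcone 5 (Claisen–Schmidt).
- O1–C2 bond: 5 → flavanone 6 by oxa-Michael closure; ring C is the only ring made.
- C3–O bond (key step, last): 6 → silyl enol ether 7 → aminooxy ketone 8 → flavonol 9. Nitrosobenzene delivers the oxygen, and cleavage of its N–O bond provides the oxidation that aromatises ring C.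
- Ring order: A and B pre-formed; C closed in step 3 and raised to the pyranone level in step 4.

Assumption: the target is a planar flavonol with no stereocentre, so it is achiral and no stereocontrol is needed.

## Route

Step 1
Reactants: 1 1-(2,4,6-trihydroxyphenyl)ethan-1-one (phloroacetophenone)
Product: 2 1-(2,4,6-trihydroxy-3,5-dimethylphenyl)ethan-1-one
Conditions: NaOMe (3.2 equiv), MeI (2.3 equiv), MeOH, 0 °C then reflux, 4 h; chromatography
Reagents that add atoms: iodomethane, CI
Why: Phloroglucinol-type C-alkylation: in MeOH the polyphenoxide of 1 reacts through carbon, and each of the two free ring positions takes one methyl; the mono-methyl and gem-dimethyl by-products are separated.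

Step 2
Reactants: 2 1-(2,4,6-trihydroxy-3,5-dimethylphenyl)ethan-1-one
Product: 3 1-(2-hydroxy-4,6-dimethoxy-3,5-dimethylphenyl)ethan-1-one
Conditions: Me2SO4 (2.1 equiv), K2CO3 (2.5 equiv), acetone, reflux, 6 h
Reagents that add atoms: dimethyl sulfate, COS(=O)(=O)OC
Why: Williamson O-methylation: the acetyl carbonyl hydrogen-bonds one ortho hydroxyl at a time and that one stays unreactive under K2CO3, so only the para and the other ortho hydroxyl are methylated.

Step 3
Reactants: 3 1-(2-hydroxy-4,6-dimethoxy-3,5-dimethylphenyl)ethan-1-one; 4 2-methoxybenzaldehyde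
Product: 6 racemic 5,7-dimethoxy-2-(2-methoxyphenyl)-6,8-dimethylchroman-4-one, via chalcone 5 (not isolated)
Conditions: KOH (50% aq, 10 equiv), EtOH, 25 °C, 48 h; then conc. HCl to pH 1, 80 °C, 16 h
Reagents that add atoms: none
Why: Claisen–Schmidt aldol condensation gives the E-chalcone, and acid then drives the 6-endo oxa-Michael addition of the phenol, which is favoured when the carbonyl carries a second ortho substituent; C2 forms as a racemate and is flattened in step 4.

Step 4
Reactants: 6 racemic 5,7-dimethoxy-2-(2-methoxyphenyl)-6,8-dimethylchroman-4-one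
Product: 9 3-hydroxy-5,7-dimethoxy-2-(2-methoxyphenyl)-6,8-dimethyl-4H-chromen-4-one, via silyl enol ether 7 (not isolated), via N-silyl aminooxy ketone 8 (not isolated)
Conditions: TMSOTf (1.3 equiv), Et3N (1.1 equiv), CH2Cl2, 0 °C, 1 h; then PhNO (1.1 equiv), −78 °C, 2 h; then DBU (3 equiv), −78 °C to 25 °C; 1 M HCl work-up
Reagents that add atoms: nitrosobenzene, O=Nc1ccccc1
Why: Proposed new method: soft enolisation gives the C3=C4 silyl enol ether, and the slight excess of silyl triflate activates the N=O group so that C3 attacks the nitroso oxygen (closest known reaction: Lewis-acid-catalysed O-selective nitroso aldol, i.e. α-aminoxylation, of silyl enol ethers of aryl ketones). DBU then removes the acidic C3–H and the weak N–O bond breaks in a Kornblum–DeLaMare-type elimination to the chroman-3,4-dione, which tautomerises to the aromatic flavonol. Nitrosobenzene is the only oxidant and ends as aniline; the aminoxide is a poor leaving group from C3, so loss of the oxygen to give the flavone should not compete; and no nucleophilic peroxide is present, so the aurone pathway that plagues alkaline-peroxide oxidation of chalcones of this substitution pattern is closed. This aminoxylation/N–O elimination sequence has not been shown on flavanones or used to reach the flavonol oxidation level.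

## Compound list

1 | 1-(2,4,6-trihydroxyphenyl)ethan-1-one (phloroacetophenone) | CC(=O)c1c(O)cc(O)cc1O | starting material
2 | 1-(2,4,6-trihydroxy-3,5-dimethylphenyl)ethan-1-one | CC(=O)c1c(O)c(C)c(O)c(C)c1O | intermediate
3 | 1-(2-hydroxy-4,6-dimethoxy-3,5-dimethylphenyl)ethan-1-one | CC(=O)c1c(O)c(C)c(OC)c(C)c1OC | intermediate
4 | 2-methoxybenzaldehyde | COc1ccccc1C=O | starting material
5 | (E)-1-(2-hydroxy-4,6-dimethoxy-3,5-dimethylphenyl)-3-(2-methoxyphenyl)prop-2-en-1-one | COc1ccccc1/C=C/C(=O)c1c(O)c(C)c(OC)c(C)c1OC | intermediate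
6 | racemic 5,7-dimethoxy-2-(2-methoxyphenyl)-6,8-dimethylchroman-4-one | COc1ccccc1C1CC(=O)c2c(OC)c(C)c(OC)c(C)c2O1 | intermediate
7 | racemic [5,7-dimethoxy-2-(2-methoxyphenyl)-6,8-dimethyl-2H-chromen-4-yl]oxy(trimethyl)silane | COc1ccccc1C1C=C(O[Si](C)(C)C)c2c(OC)c(C)c(OC)c(C)c2O1 | intermediate
8 | racemic 5,7-dimethoxy-2-(2-methoxyphenyl)-6,8-dimethyl-3-{[phenyl(trimethylsilyl)amino]oxy}chroman-4-one (mixture of 2,3-diastereomers) | COc1ccccc1C1Oc2c(C)c(OC)c(C)c(OC)c2C(=O)C1ON(c1ccccc1)[Si](C)(C)C | intermediate
9 | 3-hydroxy-5,7-dimethoxy-2-(2-methoxyphenyl)-6,8-dimethyl-4H-chromen-4-one (achiral) | COc1ccccc1-c1oc2c(C)c(OC)c(C)c(OC)c2c(=O)c1O | target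

## Step count and risks

Total steps: 4. Longest linear sequence: 4 (1 → 2 → 3 → 6 → 9).

Steps most likely to fail:

- **Step 4 (the proposed new step).** The main risks are attack at nitrogen instead of oxygen of nitrosobenzene, which would end as the 3-anilinoflavone, and sluggish N–O elimination. The fallback is the classical Kostanecki flavonol synthesis and sets out from 6. Isoamyl nitrite and conc. HCl in EtOH at 0–25 °C nitrosate C3, forming a C–N bond, to give racemic 3-(hydroxyimino)-5,7-dimethoxy-2-(2-methoxyphenyl)-6,8-dimethylchroman-4-one F1. Boiling AcOH with 10% H2SO4 hydrolyses the oxime, and the resulting 3,4-dione tautomerises to the flavonol. The route is rejoined at 9.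

- **Step 1.** Direct C-methylation gives a statistical mixture and some gem-dimethylated, dearomatised material. The fallback sets out from 1. Double Mannich aminomethylation (aq. Me2NH, aq. CH2O, EtOH, 25 °C) can only occupy the two aromatic C–H positions and gives 1-{3,5-bis[(dimethylamino)methyl]-2,4,6-trihydroxyphenyl}ethan-1-one F2. Hydrogenolysis of both benzylic C–N bonds (H2, 4 bar, Pd/C, AcOH, 60 °C) then gives the two methyl groups. The route is rejoined at 2.

- **Step 3.** The doubly ortho-substituted, electron-rich ketone may condense slowly, and the acid ring closure is an equilibrium. The fallback sets out from 3. The dianion (LDA, LiN(iPr)2, 2.2 equiv, THF, −78 °C) adds to aldehyde 4 to give racemic 3-hydroxy-1-(2-hydroxy-4,6-dimethoxy-3,5-dimethylphenyl)-3-(2-methoxyphenyl)propan-1-one F3. Mitsunobu cyclisation (PPh3, DIAD, THF, 0 to 25 °C) closes ring C by intramolecular C–O bond formation. The route is rejoined at 6.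

## Further compounds

F1 | step 4 | racemic 3-(hydroxyimino)-5,7-dimethoxy-2-(2-methoxyphenyl)-6,8-dimethylchroman-4-one (oxime geometry not defined) | COc1ccccc1C1Oc2c(C)c(OC)c(C)c(OC)c2C(=O)C1=NO
F2 | step 1 | 1-{3,5-bis[(dimethylamino)methyl]-2,4,6-trihydroxyphenyl}ethan-1-one | CC(=O)c1c(O)c(CN(C)C)c(O)c(CN(C)C)c1O
F3 | step 3 | racemic 3-hydroxy-1-(2-hydroxy-4,6-dimethoxy-3,5-dimethylphenyl)-3-(2-methoxyphenyl)propan-1-one | COc1ccccc1C(O)CC(=O)c1c(O)c(C)c(OC)c(C)c1OC
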